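## Analysis of the target

The target is a flavanone, a 2-phenylchroman-4-one in which a dihydropyranone (O1, C2, C3, C4) is fused to an aromatic A ring (C4a–C8a) and C2 carries a plain phenyl B ring. The A ring is hexasubstituted: O1 at C8a, the acyl carbon at C4a, hydroxyls at C5 and C7, and a 2,3-dihydroxybenzyl group at each of C6 and C8. C2 is the only stereocentre and is S, so there is no relative configuration to control. It is benzylic, bears O1 and lies β to the C4 ketone, so base can open the pyranone by retro-oxa-Michael elimination to an achiral 2'-hydroxychalcone, which recloses as the racemate. The sensitive groups are the two catechols (oxidation to ortho-quinones), the very electron-rich phloroglucinol-type A ring (ipso attack, reversible C-benzylation in strong acid) and this base-labile centre. The difficulty is to place two identical benzyl groups on the two remaining A-ring carbons with the correct attachment on the pendant rings. There the methylene is on C1'' and the oxygens on C2'' and C3'', a contiguous pattern that a benzylic electrophile attacking catechol would not give (it would give mainly the 3,4-dihydroxybenzyl isomer). The strategy rests on the fact that each methylene sits on an A-ring carbon ortho to a free phenol: the C7 hydroxyl lies between C6 and C8, and the C5 hydroxyl is a second neighbour of C6. Both units are therefore ortho-hydroxybenzyl groups, the products of aryl addition to ortho-quinone methides, and the core without them is (S)-pinocembrin, so C2 can be taken from the chiral pool.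

## Retrosynthetic reasoning

**Target 12 to tetra-MOM ether 11.** The four catechol O–H bonds are masked as methoxymethyl acetals and released last. Free catechols would oxidise during the sequence and would tie up a boron reagent as cyclic esters. The acetal is chosen because it also directs the metalation that makes the aryl partner, and because it leaves under mild acid, which the flavanone tolerates far better than base.

**11 to bis(aminomethyl) flavanone 2 and boronic acid 7.** Both CH2–C1'' bonds are cut. Cutting CH2–C6 and CH2–C8 instead would make the catechol side the electrophile and leave mono/bis selectivity and O- versus C-alkylation to the flavanone nucleophile, with unprotected, oxidisable partners. Cutting at C1'' makes the A ring the electrophile twice, as ortho-quinone methides 8 and 10, and stores the pendant-ring regiochemistry in the carbon–boron bond of 7. The gain is convergence: one flavanone and two aryl units are joined in one operation, through mono-arylated intermediate 9. The forward reaction must release each methide from 2 without strong base and transfer the aryl group from boron faster than the methides react with each other. The C8 methide can only form through O7, because C8a carries the ring ether; the C6 methide can use O7 or O5.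

**2 to (S)-pinocembrin 1.** The C6–CH2 and C8–CH2 bonds are cut in a Mannich sense. C6 and C8 are the only unsubstituted A-ring carbons and each is ortho or para to three oxygens, so a one-carbon iminium electrophile has no other aromatic site to attack. The gain is that the whole flavanone, C2 included, is bought as 1. The forward reaction must substitute both positions without opening the pyranone, which calls for a buffered, weakly acidic medium.

**7 to bis-acetal 4.** The C–B bond is cut to an aryllithium 5 and a trialkyl borate, via ate complex 6. Lithiation ortho to an acetal oxygen is reliable, and the two ortho positions of 4 are equivalent, so only one regioisomer can form. The boron then sits on the carbon that becomes C1'', next to the oxygen that becomes O2''.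

**4 to catechol 3.** Twofold O-alkylation of 3 installs the acetals; the two hydroxyls are equivalent.

## Alternatives that were turned down

**Alternative 1: Danheiser benzannulation to build the A ring.** The disconnection dismantles the A ring into cyclobutenone A2 and siloxyalkyne A3, each already carrying a protected 2,3-dihydroxybenzyl group. On heating, A2 opens to a vinylketene, adds to A3 (C8–C8a and C6–C7 bonds), and 6π-electrocyclisation (C4a–C8a bond) gives phenol A1.
- For: every A-ring substituent is placed by the regiochemistry of the cycloaddition, and no twofold reaction on one nucleus is needed. On regiochemical certainty of the A ring this route is stronger than the chosen one.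
- Against: A1 still lacks the pyranone and C2. C4a must be acylated and the ring closed by an asymmetric oxa-Michael step on a crowded substrate, which brings back the reversibility problem at C2. A2 and A3 each need several steps, and two silyl and four benzyl groups must be handled.
- Comparison: the chosen route buys the ring system and the stereocentre and concentrates its risk in one step; it is several times shorter.

**Alternative 2: palladium-catalysed etherification closing O1–C8a.** The disconnection is the aryl–oxygen bond. The (S)-benzylic alcohol of aryl triflate A5 would couple with C8a under palladium catalysis to give flavan A4.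
- For: the bond formed is to the aryl carbon, so the carbinol C–O bond is untouched and the configuration is retained. At the flavan oxidation level no retro-Michael opening is possible, so C2 is better protected than in the chosen route.
- Against: the triflate sits in a hexasubstituted ring between two ortho substituents, which slows oxidative addition and reductive elimination. A secondary alkoxide on palladium can undergo β-hydride elimination. C4 must later be desilylated and oxidised, and six acetals removed. A5 needs a phloroglucinol with three differentiated oxygens, two benzyl groups and an asymmetrically built side chain.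
- Comparison: the chosen route accepts some risk at C2 in exchange for a sequence of five steps instead of well over ten.

**Alternative 3: acylative ring closure at the single A-ring C–H.** The disconnection is C4–C4a. The activated carboxyl of (S)-β-aryloxy acid A7 would acylate C4a and give benzyl-protected flavanone A6.
- For: only one aromatic C–H remains, so the site of acylation is forced. Benzyl ethers leave by neutral hydrogenolysis, which is milder for the final polyphenol than the acid used in the chosen route.
- Against: A7 requires etherification of a hindered phenol at a secondary benzylic carbon with inversion, where ionisation erodes configuration. Under the strong acid needed for acylation, the β-aryloxy acid can lose the phenol to an α,β-unsaturated acid. The phenol half of A7 needs a selective twofold C-benzylation of a triphenol, which is the very selectivity problem the chosen route avoids by starting from a nucleus with only two free positions.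
- Comparison: the chosen route needs no stereocentre construction and fewer steps.

Key step: step 4

Assumption: commercial pinocembrin of natural origin is taken to be the (2S)-enantiomer shown, and its enantiomeric purity sets the ceiling for the route.

## Route

**Step 1**
Reactants: 1 (S)-pinocembrin [(2S)-5,7-dihydroxy-2-phenylchroman-4-one]
Product: 2 (2S)-6,8-bis[(dimethylamino)methyl]-5,7-dihydroxy-2-phenylchroman-4-one
Conditions: 37% aq. CH2O (3 equiv), 40% aq. Me2NH (3 equiv), AcOH (6 equiv), EtOH, 0 °C → rt; work-up at pH 7–8 (NaHCO3), cold
Reagents that add atoms: formaldehyde C=O; dimethylamine CNC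
Why: Mannich aminomethylation, an electrophilic aromatic substitution by the methyleneiminium ion formed in situ; C6 and C8 are the only free positions of the phloroglucinol-type ring and both are activated by three oxygens, so the second substitution should follow the first. The acetate buffer keeps the medium weakly acidic, where retro-oxa-Michael opening of the pyranone is slow, so C2 should be retained; aminomethylation at C3 through the enol is not expected at room temperature.

**Step 2**
Reactants: 3 catechol
Product: 4 1,2-bis(methoxymethoxy)benzene
Conditions: NaH (2.4 equiv), DMF, 0 °C; MOMCl (2.4 equiv), 0 °C → rt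
Reagents that add atoms: chloromethyl methyl ether COCCl
Why: Williamson-type O-alkylation of the bis-phenoxide by the reactive α-chloro ether; the two hydroxyls are equivalent, so a single product should form.

**Step 3**
Reactants: 4 1,2-bis(methoxymethoxy)benzene
Product: 7 [2,3-bis(methoxymethoxy)phenyl]boronic acid, via aryllithium 5 (not isolated), via lithium triisopropoxyborate 6 (not isolated)
Conditions: n-BuLi, TMEDA, THF, −20 → 0 °C; B(OiPr)3, −78 °C → rt; sat. aq. NH4Cl, 0 °C
Reagents that add atoms: triisopropyl borate CC(C)OB(OC(C)C)OC(C)C; water O; n-butyllithium [Li]CCCC (lithium of 5 and 6 only)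
Why: Directed ortho-metalation: the acetal oxygen coordinates lithium and directs deprotonation to the adjacent carbon, and the two ortho positions of 4 are equivalent. The aryllithium is trapped by the borate as ate complex 6, which buffered water hydrolyses to the boronic acid without touching the acetals.

**Step 4**
Reactants: 2 (2S)-6,8-bis[(dimethylamino)methyl]-5,7-dihydroxy-2-phenylchroman-4-one; 7 [2,3-bis(methoxymethoxy)phenyl]boronic acid
Product: 11 (2S)-6,8-bis[2,3-bis(methoxymethoxy)benzyl]-5,7-dihydroxy-2-phenylchroman-4-one, via C8 quinone methide 8 (not isolated), via monoarylated aminomethyl flavanone 9 (not isolated), via C6 quinone methide 10 (not isolated)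
Conditions: 7 (5 equiv), PhMe–1,4-dioxane, 90 °C, N2 sweep, slow addition of 2; then aq. pH 7 buffer, rt
Reagents that add atoms: none
Why: The reaction type is the known addition of arylboron reagents to ortho-quinone methides released in situ from ortho-hydroxybenzylamines (a Petasis-type aryl transfer), here used at two sites of one nucleus. The boronic acid engages the C7 oxygen and the neighbouring nitrogen, dimethylamine leaves and methide 8 forms; the aryl group then migrates from tetracoordinate boron to the exocyclic methylene through a six-membered array (O7–B–C1''···CH2–C8–C7), which restores the aromatic A ring and gives 9 as its aryl borate. The same sequence at C6, through O7 after borate exchange or through O5, passes through 10 and gives 11 after hydrolytic work-up; the order of the two sites is immaterial and C8 is drawn first only for definiteness. No ring is closed and no stereocentre is created, so C2 is a spectator. On the pendant ring the new bond forms at the carbon that carried boron, which fixes the C1''/O2''/O3'' pattern. The A ring of 2 has no unsubstituted carbon, so one flavanone can be C-alkylated by the methide of another only through ipso attack, and slow addition of 2 into excess 7 keeps the methide concentration low. No base stronger than the liberated dimethylamine is present, and this is bound by the excess boronic acid and swept out, so retro-oxa-Michael opening at C2 should not compete; the excess of 7 also covers the part held as a chelate at O5/O4 and the part lost by protodeboronation.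

**Step 5**
Reactants: 11 (2S)-6,8-bis[2,3-bis(methoxymethoxy)benzyl]-5,7-dihydroxy-2-phenylchroman-4-one
Product: 12 (2S)-6,8-bis(2,3-dihydroxybenzyl)-5,7-dihydroxy-2-phenylchroman-4-one (target)
Conditions: HCl (ca. 1 M) in degassed MeOH, 0 → 40 °C, Ar
Reagents that add atoms: none
Why: Acid-catalysed methanolysis of the four aryl methoxymethyl acetals (transacetalisation; the C1 unit leaves as the dimethyl acetal). Dilute acid at mild temperature should neither open the pyranone, which is a base-mediated process, nor cleave the diarylmethane links, and exclusion of air protects the catechols.

## Compound list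

1 | (S)-pinocembrin, (2S)-5,7-dihydroxy-2-phenylchroman-4-one | O=C1C[C@@H](c2ccccc2)Oc2cc(O)cc(O)c21 | starting material
2 | (2S)-6,8-bis[(dimethylamino)methyl]-5,7-dihydroxy-2-phenylchroman-4-one | O=C1C[C@@H](c2ccccc2)Oc2c(CN(C)C)c(O)c(CN(C)C)c(O)c21 | intermediate
3 | catechol | Oc1ccccc1O | starting material
4 | 1,2-bis(methoxymethoxy)benzene | COCOc1ccccc1OCOC | intermediate
5 | [2,3-bis(methoxymethoxy)phenyl]lithium | [Li]c1cccc(OCOC)c1OCOC | intermediate
6 | lithium [2,3-bis(methoxymethoxy)phenyl]tri(propan-2-yloxy)borate | [Li+].COCOc1cccc([B-](OC(C)C)(OC(C)C)OC(C)C)c1OCOC | intermediate
7 | [2,3-bis(methoxymethoxy)phenyl]boronic acid | OB(O)c1cccc(OCOC)c1OCOC | intermediate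
8 | (2S)-6-[(dimethylamino)methyl]-5-hydroxy-8-methylidene-2-phenyl-2,3-dihydrochromene-4,7(8H)-dione (C8 ortho-quinone methide) | O=C1C[C@@H](c2ccccc2)OC2=C1C(O)=C(CN(C)C)C(=O)C2=C | intermediate
9 | (2S)-8-[2,3-bis(methoxymethoxy)benzyl]-6-[(dimethylamino)methyl]-5,7-dihydroxy-2-phenylchroman-4-one | O=C1C[C@@H](c2ccccc2)Oc2c(Cc3cccc(OCOC)c3OCOC)c(O)c(CN(C)C)c(O)c21 | intermediate
10 | (2S)-8-[2,3-bis(methoxymethoxy)benzyl]-5-hydroxy-6-methylidene-2-phenyl-2,3-dihydrochromene-4,7(6H)-dione (C6 ortho-quinone methide) | O=C1C[C@@H](c2ccccc2)OC2=C(Cc3cccc(OCOC)c3OCOC)C(=O)C(=C)C(O)=C12 | intermediate
11 | (2S)-6,8-bis[2,3-bis(methoxymethoxy)benzyl]-5,7-dihydroxy-2-phenylchroman-4-one | O=C1C[C@@H](c2ccccc2)Oc2c(Cc3cccc(OCOC)c3OCOC)c(O)c(Cc3cccc(OCOC)c3OCOC)c(O)c21 | intermediate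
12 | (2S)-6,8-bis(2,3-dihydroxybenzyl)-5,7-dihydroxy-2-phenylchroman-4-one | O=C1C[C@@H](c2ccccc2)Oc2c(Cc3cccc(O)c3O)c(O)c(Cc3cccc(O)c3O)c(O)c21 | target

## Step count and least certain steps

Total: 5 steps. Longest linear sequence: 4 steps (3 → 4 → 7 → 11 → 12; steps 2, 3, 4, 5).

**Step 4 (key step).** The most likely failures are:
- stalling after the first aryl transfer, because the second methide must form on a more hindered and less basic intermediate;
- self-reaction of the methides (hetero-Diels–Alder dimerisation, ipso attack with loss of an iminium unit, re-addition of amine) outrunning aryl transfer;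
- protodeboronation of the ortho-alkoxy boronic acid at the temperature needed;
- partial loss of configuration at C2 through amine-promoted ring opening.

Fallback, setting out from 1 and returning at 12: the polarity is reversed. 1 is heated with an excess of 2,3-dihydroxybenzyl alcohol F1 (purchasable) and anhydrous ZnCl2 in 1,4-dioxane. The Lewis acid ionises F1 to its own ortho-quinone methide, and C6 and C8 of 1 attack it in a Friedel–Crafts sense, a known way to ortho-hydroxybenzylate phloroglucinol-type flavanones. The benzylic carbon of F1 is already C1'' with oxygen on C2'' and C3'', so the pattern is correct, and water is the only by-product. This bypasses 2, 7 and 11 and needs no protecting groups, at the price of mono/bis mixtures and self-condensation of F1, to be dealt with by chromatography.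

**Step 1.** The most likely failures are incomplete second substitution giving mixtures of mono- and bis-Mannich bases, premature loss of amine from the product leading to methylene-bridged oligomers, and erosion of configuration at C2 if the medium drifts basic. Fallback, setting out from 1 and returning at 2: the three-component condensation is replaced by a preformed electrophile. 1 is treated with dimethylmethyleneiminium iodide (Eschenmoser's salt) in MeCN–CH2Cl2 at 0 °C → rt, with no free amine or water present. The product separates as the bis(hydroiodide) F2, which is partitioned between EtOAc and cold aqueous NaHCO3 to release 2.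

**Step 3.** The most likely failures are over-addition of the aryllithium to the borate (borinic by-products), and protodeboronation or anhydride formation during work-up and purification of the free boronic acid. Fallback, setting out from 4 and returning at 7: aryllithium 5, generated as in step 3, is quenched with 2-isopropoxy-4,4,5,5-tetramethyl-1,3,2-dioxaborolane. This gives pinacol boronate F3, which is neutral and tolerates chromatography. Oxidative cleavage of the pinacol unit with NaIO4/NH4OAc in aqueous acetone at rt then gives 7 under conditions that leave the acetals intact.

**Step 5.** The most likely failures are incomplete cleavage of the hindered acetals on O2'', capture of the oxocarbenium fragment by the electron-rich rings, acid-promoted scrambling of the hydroxybenzyl groups, and air oxidation of the released catechols. Fallback, setting out from 2 and returning at 12, with benzyl ethers in place of the acetals so that the last step is neutral: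
- 3-bromocatechol F4 (purchased) is O-benzylated (BnBr, K2CO3, DMF) to 1,2-bis(benzyloxy)-3-bromobenzene F5.
- Bromine–lithium exchange (n-BuLi, THF, −78 °C), borate quench and dilute acid hydrolysis give [2,3-bis(benzyloxy)phenyl]boronic acid F6.
- F6 is combined with 2 under the conditions of step 4 to give the tetrabenzyl flavanone F7 (the same compound as A6).
- Hydrogenolysis (H2, Pd/C, EtOAc–MeOH, rt) releases 12.

## Further compounds

F1 | step 4 | 2,3-dihydroxybenzyl alcohol | OCc1cccc(O)c1O
F2 | step 1 | (2S)-6,8-bis[(dimethylamino)methyl]-5,7-dihydroxy-2-phenylchroman-4-one bis(hydroiodide) | O=C1C[C@@H](c2ccccc2)Oc2c(CN(C)C)c(O)c(CN(C)C)c(O)c21.I.I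
F3 | step 3 | 2-[2,3-bis(methoxymethoxy)phenyl]-4,4,5,5-tetramethyl-1,3,2-dioxaborolane | COCOc1cccc(B2OC(C)(C)C(C)(C)O2)c1OCOC
F4 | step 5 | 3-bromocatechol (3-bromobenzene-1,2-diol) | Oc1cccc(Br)c1O
F5 | step 5 | 1,2-bis(benzyloxy)-3-bromobenzene | Brc1cccc(OCc2ccccc2)c1OCc1ccccc1
F6 | step 5 | [2,3-bis(benzyloxy)phenyl]boronic acid | OB(O)c1cccc(OCc2ccccc2)c1OCc1ccccc1
F7 | step 5 | (2S)-6,8-bis[2,3-bis(benzyloxy)benzyl]-5,7-dihydroxy-2-phenylchroman-4-one | O=C1C[C@@H](c2ccccc2)Oc2c(Cc3cccc(OCc4ccccc4)c3OCc3ccccc3)c(O)c(Cc3cccc(OCc4ccccc4)c3OCc3ccccc3)c(O)c21
A1 | alternative 1 | 2,4-bis[2,3-bis(benzyloxy)benzyl]-3,5-bis(triisopropylsilyloxy)phenol | Oc1cc(O[Si](C(C)C)(C(C)C)C(C)C)c(Cc2cccc(OCc3ccccc3)c2OCc2ccccc2)c(O[Si](C(C)C)(C(C)C)C(C)C)c1Cc1cccc(OCc2ccccc2)c1OCc1ccccc1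
A2 | alternative 1 | 2-[2,3-bis(benzyloxy)benzyl]-3-(triisopropylsilyloxy)cyclobut-2-en-1-one | O=C1CC(O[Si](C(C)C)(C(C)C)C(C)C)=C1Cc1cccc(OCc2ccccc2)c1OCc1ccccc1
A3 | alternative 1 | 1,2-bis(benzyloxy)-3-[3-(triisopropylsilyloxy)prop-2-yn-1-yl]benzene | CC(C)[Si](C(C)C)(C(C)C)OC#CCc1cccc(OCc2ccccc2)c1OCc1ccccc1
A4 | alternative 2 | (2S)-4-(tert-butyldimethylsilyloxy)-6,8-bis[2,3-bis(methoxymethoxy)benzyl]-5,7-bis(methoxymethoxy)-2-phenylchromane | CC(C)(C)[Si](C)(C)OC1C[C@@H](c2ccccc2)Oc2c(Cc3cccc(OCOC)c3OCOC)c(OCOC)c(Cc3cccc(OCOC)c3OCOC)c(OCOC)c21
A5 | alternative 2 | 2-[(3S)-1-(tert-butyldimethylsilyloxy)-3-hydroxy-3-phenylpropyl]-4,6-bis[2,3-bis(methoxymethoxy)benzyl]-3,5-bis(methoxymethoxy)phenyl trifluoromethanesulfonate | O[C@H](c1ccccc1)CC(O[Si](C)(C)C(C)(C)C)c1c(OS(=O)(=O)C(F)(F)F)c(Cc2cccc(OCOC)c2OCOC)c(OCOC)c(Cc2cccc(OCOC)c2OCOC)c1OCOC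
A6 | alternative 3 | (2S)-6,8-bis[2,3-bis(benzyloxy)benzyl]-5,7-dihydroxy-2-phenylchroman-4-one | O=C1C[C@@H](c2ccccc2)Oc2c(Cc3cccc(OCc4ccccc4)c3OCc3ccccc3)c(O)c(Cc3cccc(OCc4ccccc4)c3OCc3ccccc3)c(O)c21
A7 | alternative 3 | (3S)-3-{2,4-bis[2,3-bis(benzyloxy)benzyl]-3,5-dihydroxyphenoxy}-3-phenylpropanoic acid | OC(=O)C[C@@H](c1ccccc1)Oc1cc(O)c(Cc2cccc(OCc3ccccc3)c2OCc2ccccc2)c(O)c1Cc1cccc(OCc2ccccc2)c1OCc1ccccc1
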